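Baeomycesic acid is cut at the depside ester into a ring A acid and a ring B phenol, and ring A is traced back to 2,4-dimethoxy-6-methylbenzoic acid. Everything rests on the contiguous array of ring A, in which the C6 methyl, the C1 carboxyl carbon and the C2 oxygen sit on three neighbouring atoms: this is the pattern left when a methyl nucleophile and CO2 add across a 3-alkoxyaryne. One flask thus forms the C6–CH3 and C1–CO2H bonds with the regiochemistry fixed. The precursor is 2-bromo-1-fluoro-3,5-dimethoxybenzene, with bromine between fluorine and a methoxy group. Chelation-controlled demethylation at O2, formylation at C3, coupling to benzyl-protected ring B and hydrogenolysis finish the route.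

Key step: step 2

Remark: ring A is the formyl-bearing benzoyl ring (C1 carboxyl carbon, C2 OH, C3 CHO, C4 OMe, C6 CH3) and ring B is the benzoic acid ring (primed locants); the target has no stereocentre. The ring A carboxyl group is carried as a benzyl ester through the formylation because Cl2CHOMe converts free carboxylic acids into acyl chlorides.

Step 1
Reactants: 1 1-fluoro-3,5-dimethoxybenzene; 2 N-bromosuccinimide
Product: 3 2-bromo-1-fluoro-3,5-dimethoxybenzene
Conditions: NBS (1.0 equiv), MeCN, 0 → 25 °C
Reagents that add atoms: N-bromosuccinimide, O=C1CCC(=O)N1Br
Why: Electrophilic aromatic bromination: the carbon ortho to fluorine is para to one methoxy group and ortho to the other and is less crowded than the carbon between the two methoxy groups, so bromine should enter there, and any minor isomer is removed by recrystallisation.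

Step 2
Reactants: 3 2-bromo-1-fluoro-3,5-dimethoxybenzene; 4 methylmagnesium bromide; 5 carbon dioxide
Product: 9 2,4-dimethoxy-6-methylbenzoic acid, via 2-fluoro-4,6-dimethoxyphenyllithium 6 (not isolated), via 3,5-dimethoxybenzyne 7 (not isolated), via 2,4-dimethoxy-6-methylphenylmagnesium bromide 8 (not isolated)
Conditions: n-BuLi (1.0 equiv), THF, −78 °C; MeMgBr (4 equiv), −78 → 50 °C; CO2 (g), −20 → 25 °C; aq HCl
Reagents that add atoms: methylmagnesium bromide, C[Mg]Br; carbon dioxide, O=C=O
Why: Bromine–lithium exchange puts the metal on the carbon between fluorine and a methoxy group (6), and warming in the presence of MeMgBr expels metal fluoride, so aryne 7 can form at that one position only. The methoxy group beside the triple bond distorts and polarises it, so the methyl–magnesium bond adds with methyl at the distal carbon (future C6) and magnesium at the proximal carbon (future C1), where the developing negative charge is stabilised inductively and by O–Mg coordination, giving 8. The crowded aryl Grignard 8 is then carboxylated by CO2, so the C6–CH3 and C1–CO2H bonds are both made in one flask. The closest known reaction type is the addition of alkyl Grignard or alkyllithium reagents to 3-alkoxyarynes generated from ortho-metalated fluoroanisoles, followed by CO2 capture, as used for 6-alkyl-2-alkoxybenzoic acids. No ring is closed and no stereocentre is formed. The step needs a single aryne and a single direction of addition, which the bromine position and the flanking methoxy group secure, while the excess of MeMgBr should outcompete 6 and 8 as nucleophiles and ends as water-soluble acetate.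

Step 3
Reactants: 9 2,4-dimethoxy-6-methylbenzoic acid
Product: 10 2-hydroxy-4-methoxy-6-methylbenzoic acid (everninic acid)
Conditions: BCl3 (2.5 equiv), CH2Cl2, −78 → 0 °C; H2O
Reagents that add atoms: none
Why: Chelation-directed Lewis-acid ether cleavage: boron bound to the carboxyl oxygen coordinates only the neighbouring C2 methoxy oxygen in a six-membered chelate, chloride then removes that methyl group, and the remote C4 methoxy group should be untouched at this temperature.

Step 4
Reactants: 10 2-hydroxy-4-methoxy-6-methylbenzoic acid; 11 benzyl bromide
Product: 12 benzyl 2-hydroxy-4-methoxy-6-methylbenzoate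
Conditions: BnBr (1.05 equiv), KHCO3, DMF, 25 °C
Reagents that add atoms: benzyl bromide, BrCc1ccccc1
Why: SN2 alkylation of the carboxylate: bicarbonate ionises only the carboxylic acid, the hydrogen-bonded C2 phenol stays protonated, and the benzyl ester should form without ether formation.

Step 5
Reactants: 12 benzyl 2-hydroxy-4-methoxy-6-methylbenzoate; 13 dichloromethyl methyl ether
Product: 14 benzyl 3-formyl-2-hydroxy-4-methoxy-6-methylbenzoate
Conditions: Cl2CHOMe (1.5 equiv), TiCl4 (2.2 equiv), CH2Cl2, −10 → 0 °C; ice, aq HCl
Reagents that add atoms: dichloromethyl methyl ether, COC(Cl)Cl; water, O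
Why: Rieche formylation (Friedel–Crafts type): titanium held by the C2 phenoxide and the C4 methoxy oxygen should deliver the chloromethoxycarbenium ion to C3, the only free position ortho to the phenol and the site favoured electronically in chelated salicylates, and aqueous work-up releases the aldehyde.

Step 6
Reactants: 14 benzyl 3-formyl-2-hydroxy-4-methoxy-6-methylbenzoate
Product: 15 3-formyl-2-hydroxy-4-methoxy-6-methylbenzoic acid
Conditions: H2 (1 atm), 10% Pd/C, EtOAc, 25 °C, stopped after 1 equiv H2
Reagents that add atoms: none
Why: Heterogeneous hydrogenolysis of the benzylic ester C–O bond: it should outpace reduction of the formyl group, which is deactivated by its hydrogen bond to the C2 hydroxyl, provided hydrogen uptake is limited to one equivalent.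

Step 7
Reactants: 16 methyl 2,4-dihydroxy-3,6-dimethylbenzoate
Product: 17 2,4-dihydroxy-3,6-dimethylbenzoic acid
Conditions: conc. H2SO4, 0 → 25 °C; then ice-water
Reagents that add atoms: water, O
Why: Acid-mediated ester cleavage through an acylium ion, the pathway used for 2,6-disubstituted benzoates: the two ortho substituents and the two hydroxyl donors favour ionisation in cold sulfuric acid, quenching on ice gives the acid, and the hot base or hot aqueous acid that would decarboxylate it is avoided.

Step 8
Reactants: 17 2,4-dihydroxy-3,6-dimethylbenzoic acid; 11 benzyl bromide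
Product: 18 benzyl 2,4-dihydroxy-3,6-dimethylbenzoate
Conditions: BnBr (1.0 equiv), KHCO3, DMF, 25 °C
Reagents that add atoms: benzyl bromide, BrCc1ccccc1
Why: SN2 alkylation of the carboxylate: with bicarbonate and one equivalent of benzyl bromide only the carboxylate is alkylated, so both phenols should stay free, and the mild temperature avoids decarboxylation.

Step 9
Reactants: 15 3-formyl-2-hydroxy-4-methoxy-6-methylbenzoic acid; 18 benzyl 2,4-dihydroxy-3,6-dimethylbenzoate
Product: 20 benzyl 4-[(3-formyl-2-hydroxy-4-methoxy-6-methylbenzoyl)oxy]-2-hydroxy-3,6-dimethylbenzoate, via 3-formyl-2-hydroxy-4-methoxy-6-methylbenzoic trifluoroacetic anhydride 19 (not isolated)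
Conditions: (CF3CO)2O (excess), toluene, 25 °C
Reagents that add atoms: none
Why: Mixed-anhydride esterification: trifluoroacetic anhydride converts acid 15 into the aroyl trifluoroacetate 19, which should acylate the free C4′ hydroxyl of 18, whereas the C2′ hydroxyl of 18 and the C2 hydroxyl of ring A are tied up in hydrogen bonds to carbonyl groups and flanked by substituents, so a single depside is expected.

Step 10
Reactants: 20 benzyl 4-[(3-formyl-2-hydroxy-4-methoxy-6-methylbenzoyl)oxy]-2-hydroxy-3,6-dimethylbenzoate
Product: 21 baeomycesic acid
Conditions: H2 (1 atm), 10% Pd/C, EtOAc, 25 °C, stopped after 1 equiv H2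
Reagents that add atoms: none
Why: Hydrogenolysis of the benzyl ester as in step 6: the aryl ester linkage, the methyl ether and the chelated aldehyde should survive when hydrogen uptake is limited to one equivalent.

Compound list
1 | 1-fluoro-3,5-dimethoxybenzene | COc1cc(F)cc(OC)c1 | starting material
2 | N-bromosuccinimide | O=C1CCC(=O)N1Br | starting material
3 | 2-bromo-1-fluoro-3,5-dimethoxybenzene | COc1cc(F)c(Br)c(OC)c1 | intermediate
4 | methylmagnesium bromide | C[Mg]Br | starting material
5 | carbon dioxide | O=C=O | starting material
6 | 2-fluoro-4,6-dimethoxyphenyllithium | COc1cc(F)c([Li])c(OC)c1 | intermediate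
7 | 3,5-dimethoxybenzyne | COC1=CC(OC)=CC#C1 | intermediate
8 | 2,4-dimethoxy-6-methylphenylmagnesium bromide | COc1cc(C)c([Mg]Br)c(OC)c1 | intermediate
9 | 2,4-dimethoxy-6-methylbenzoic acid | COc1cc(C)c(C(=O)O)c(OC)c1 | intermediate
10 | 2-hydroxy-4-methoxy-6-methylbenzoic acid (everninic acid) | COc1cc(C)c(C(=O)O)c(O)c1 | intermediate
11 | benzyl bromide | BrCc1ccccc1 | starting material
12 | benzyl 2-hydroxy-4-methoxy-6-methylbenzoate | COc1cc(C)c(C(=O)OCc2ccccc2)c(O)c1 | intermediate
13 | dichloromethyl methyl ether | COC(Cl)Cl | starting material
14 | benzyl 3-formyl-2-hydroxy-4-methoxy-6-methylbenzoate | COc1cc(C)c(C(=O)OCc2ccccc2)c(O)c1C=O | intermediate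
15 | 3-formyl-2-hydroxy-4-methoxy-6-methylbenzoic acid | COc1cc(C)c(C(=O)O)c(O)c1C=O | intermediate
16 | methyl 2,4-dihydroxy-3,6-dimethylbenzoate | COC(=O)c1c(C)cc(O)c(C)c1O | starting material
17 | 2,4-dihydroxy-3,6-dimethylbenzoic acid | Cc1cc(O)c(C)c(O)c1C(=O)O | intermediate
18 | benzyl 2,4-dihydroxy-3,6-dimethylbenzoate | Cc1cc(O)c(C)c(O)c1C(=O)OCc1ccccc1 | intermediate
19 | 3-formyl-2-hydroxy-4-methoxy-6-methylbenzoic trifluoroacetic anhydride | COc1cc(C)c(C(=O)OC(=O)C(F)(F)F)c(O)c1C=O | intermediate
20 | benzyl 4-[(3-formyl-2-hydroxy-4-methoxy-6-methylbenzoyl)oxy]-2-hydroxy-3,6-dimethylbenzoate | COc1cc(C)c(C(=O)Oc2cc(C)c(C(=O)OCc3ccccc3)c(O)c2C)c(O)c1C=O | intermediate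
21 | baeomycesic acid, 4-[(3-formyl-2-hydroxy-4-methoxy-6-methylbenzoyl)oxy]-2-hydroxy-3,6-dimethylbenzoic acid | COc1cc(C)c(C(=O)Oc2cc(C)c(C(=O)O)c(O)c2C)c(O)c1C=O | target

Total step count: 10.
Longest linear sequence: 8 steps (steps 1 to 6, then 9 and 10); the ring B branch (steps 7 and 8) joins at step 9.

Steps most likely to fail

Step 2. The aryl–metal species 6 and 8 may add to aryne 7 faster than the methyl–magnesium reagent does, which would lead to biaryl and oligomer formation. The aryne may also be released before enough methyl nucleophile is in place, and carboxylation of the crowded Grignard 8 may stay incomplete. The fallback makes the same two bonds in a polar, stepwise way without an aryne. Setting out from 3, bromine–lithium exchange with n-BuLi in THF at −78 °C and quenching with CO2 at that temperature, before lithium fluoride is lost, should give 2-fluoro-4,6-dimethoxybenzoic acid F1. Treatment of F1 with excess MeMgBr (4) in THF at reflux should then replace the fluoride ortho to the magnesium carboxylate by methyl. This is the carboxylate-assisted nucleophilic aromatic substitution known for unprotected ortho-fluorobenzoic acids with Grignard reagents, and fluoride should leave in preference to the ortho methoxy group. The fallback comes back to the route at 9.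

Step 5. Electrophilic attack may occur at C5 instead of C3, and the Lewis acid may cleave the benzyl ester. The fallback replaces the Friedel–Crafts process by a magnesium phenoxide-directed ortho-formylation. Setting out from 12, MgCl2, Et3N and paraformaldehyde in MeCN at reflux should bind formaldehyde to the magnesium phenoxide, from where it can reach only C3. This gives the magnesium salt of benzyl 2-hydroxy-3-(hydroxymethyl)-4-methoxy-6-methylbenzoate F2, which should be oxidised in the same flask by hydride transfer to a second formaldehyde. The conditions are basic, so the benzyl ester is not at risk, and the fallback comes back to the route at 14.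

Step 10. The formyl group may be over-reduced to a hydroxymethyl or methyl group during hydrogenolysis, or debenzylation may stay incomplete if the reaction is stopped early. The fallback changes the ring B ester to an acid-labile one, so that no hydrogenation is needed at the end. Setting out from 17, N,N′-diisopropyl-O-tert-butylisourea in CH2Cl2 at 25 °C should esterify only the carboxyl group and give tert-butyl 2,4-dihydroxy-3,6-dimethylbenzoate F3. Carbodiimide coupling of F3 with acid 15 (DCC, toluene/Et2O, 25 °C) should give tert-butyl 4-[(3-formyl-2-hydroxy-4-methoxy-6-methylbenzoyl)oxy]-2-hydroxy-3,6-dimethylbenzoate F4. TFA in CH2Cl2 with anisole as cation scavenger at 0 → 25 °C should then remove the tert-butyl group without touching the aldehyde, the methyl ether or the depside ester. The fallback comes back to the route at 21.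

Further compounds
F1 | step 2 | 2-fluoro-4,6-dimethoxybenzoic acid | COc1cc(F)c(C(=O)O)c(OC)c1
F2 | step 5 | benzyl 2-hydroxy-3-(hydroxymethyl)-4-methoxy-6-methylbenzoate | COc1cc(C)c(C(=O)OCc2ccccc2)c(O)c1CO
F3 | step 10 | tert-butyl 2,4-dihydroxy-3,6-dimethylbenzoate | Cc1cc(O)c(C)c(O)c1C(=O)OC(C)(C)C
F4 | step 10 | tert-butyl 4-[(3-formyl-2-hydroxy-4-methoxy-6-methylbenzoyl)oxy]-2-hydroxy-3,6-dimethylbenzoate | COc1cc(C)c(C(=O)Oc2cc(C)c(C(=O)OC(C)(C)C)c(O)c2C)c(O)c1C=O
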